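The data are simulated with constants of no real substance; the scatter is artificial.

Start at the late end: take the last reading of each run, at 57 min, and follow one substrate molecule.

| setting | dusk | midnight | winter | dawn | summer |
|---|---|---|---|---|---|
| substrate | 250 mM | 100 mM | 250 mM | 250 mM | 250 mM |
| free catalyst | 0.500 mM | 0.500 mM | 0.250 mM | 0.500 mM | 0.110 mM |
| product |  |  |  | 75.0 mM |  |
| time |  |  |  |  | 57 min |

| run | time / min | [product] / mM |
|---|---|---|
| dusk run | 9.5 | 41.4 |
| dusk run | 19 | 71.9 |
| dusk run | 28 | 98.7 |
| dusk run | 38 | 120.3 |
| dusk run | 48 | 138.1 |
| dusk run | 57 | 153.0 |
| midnight run | 9.5 | 17.2 |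
| midnight run | 19 | 30.7 |
| midnight run | 28 | 42.9 |
| midnight run | 38 | 49.3 |
| midnight run | 48 | 57.5 |
| midnight run | 57 | 63.7 |
| winter run | 9.5 | 25.5 |
| winter run | 19 | 50.1 |
| winter run | 28 | 67.1 |
| winter run | 38 | 86.6 |
| winter run | 48 | 99.7 |
| winter run | 57 | 113.5 |
| dawn run | 9.5 | 110.3 |
| dawn run | 19 | 140.2 |
| dawn run | 28 | 162.7 |
| dawn run | 38 | 183.6 |
| dawn run | 48 | 201.4 |
| dawn run | 57 | 216.1 |

(each reading ± 0.8 mM)

- Overall: substrate -> product, with free catalyst as catalyst.
- Constant volume, constant temperature.
- Readings of a species count what is bound in complexes too.
- An order is taken over about fifteen percent of the charge, up and down.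

- the exponent of [substrate] in the starting rate at the charge of the dusk run (at the point where two percent of the substrate have become product) (one fixed amount of product, the same in the runs compared)
- the exponent of [free catalyst] in the starting rate at the charge of the dusk run (at the point where two percent of the substrate have become product)
- the midnight run starts with 150 mM less of substrate than the dusk run, and with no product. Compared where both hold the same amount of substrate, once fifteen percent of what the midnight run was charged with has turned into product, is the midnight run faster, slower or alike (within a tenth)?
- product in the summer run at 57 min, as a share of the substrate charged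
- which of these the readings show (the catalyst wakes slowly / the substrate is lost by itself / the substrate pairs with itself / nothing beyond the main steps / the product speeds the reaction / the product ties up the catalyst)

Define the pace, a pseudo-first-order constant: the natural log of substrate charged over substrate left, divided by the time. It is that molecule's average chance of turning per minute.

| run | free catalyst charged | substrate left | pace |
|---|---|---|---|
| dusk | 0.500 mM | 97.0 mM | 0.0166 min⁻¹ |
| midnight | 0.500 mM | 36.3 mM | 0.0178 min⁻¹ |
| winter | 0.250 mM | 136 mM | 0.0106 min⁻¹ |
| dawn | 0.500 mM | 109 mM | 0.0146 min⁻¹ |

Read midnight against dusk. The substrate charge falls from 250 mM to 100 mM, yet the pace changes by a factor of just 1.07. So I put the substrate exponent near one.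

Read dawn against dusk. Dawn starts with 75.0 mM of product, and its pace is slower than dusk's. So product holds the reaction back, and I read that as product tying up the catalyst. At equal substrate the dusk run carries 150 mM more product than the midnight run, so I call midnight faster.

Read winter against dusk. Winter has half of dusk's catalyst, but 0.639 of its pace, which is more than the catalyst ratio. Name the rule: the catalyst exponent 0.646, the power of the catalyst charge that the pace follows, with the substrate charge held at 250 mM and the time at 57 min.

Now step down from winter to summer, with the same substrate charge. The exponent gives a summer pace of 0.00625 min⁻¹. Over 57 min that turns 30.0% of the charge.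

The forecast gives 0.92, 0.65, faster, 30% and the product ties up the catalyst. Its ground for the catalyst order: “That suggests part of the catalyst sits in a resting dimer-like reservoir.” Its substrate exponent is 0.92, where I say about one.

The flask gives 1.0, 0.63, faster, 29.2% and the product ties up the catalyst.

    2 free catalyst ⇌ catalyst dimer, settled at all times (3640 L mol⁻¹)
    free catalyst + substrate → product + free catalyst (97.20 L mol⁻¹ min⁻¹)
    free catalyst + product ⇌ catalyst-product complex, settled at all times (8.110 L mol⁻¹)

Turn the summer result back into a pace, 0.00605 min⁻¹. Against winter that gives a catalyst exponent of 0.685, above the 0.646 from dusk and winter. The forecast's 30% would part further from a summer run with a lower exponent: the power-law fit's 32.4% needs 0.530. Carry 0.646 from dusk to the winter run, past its last reading: the pace 0.0106 min⁻¹ puts half the charge at 65.3 min, and the winter run reaches it at 66.9 min.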